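A chemist who wants an order in second substrate from runs that never change its charge has to read it where it falls by itself.

the same everywhere: solid substrate 0.082 M
- south-west: second substrate 0.041 M; enzyme 0.52 µM; the very flask that is asked about, followed so far
- south-east: second substrate 0.041 M; enzyme 0.78 µM; run made earlier
- flask: second substrate 0.0410 M; enzyme 0.52 µM

| south-west: time / min | south-west: target / % | south-east: time / min | south-east: target / % |
|---|---|---|---|
| 6.00 | 0.7 | 8.00 | 0.7 |
| 12.0 | 2.8 | 25.0 | 9.3 |
| 15.0 | 3.0 | 40.0 | 17.3 |
| 25.0 | 7.6 | 60.0 | 27.9 |
| 30.0 | 8.4 | 90.0 | 40.9 |

(each reading ± 0.5 percentage points)

- solid substrate is a solid; its amount is given per volume of the solution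
- the numbers in the tables scatter with a standard deviation of 0.5 percentage points
- at the start none of the solid substrate is in solution
- what has only dissolved of solid substrate counts as not reacted
- no earlier run changes the charge of second substrate; that part of a forecast is a guess

- apparent order in second substrate when 10% of the solid substrate are converted (what has only dissolved counts as not reacted) (percent change of the rate of making target for one percent more second substrate charged)

Does the south-east run speak for the flask asked about? With the same charges of solid substrate and second substrate it holds 1.50 times the enzyme, and its readings climb 1.71 times as fast on the straight stretch, so I borrow its shape.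

How far does its rate sag? I take one second substrate per target, which makes second substrate the limiting reagent by charge. In the south-east run the slope from 60.0 min to 90.0 min is 0.815 of the slope from 25.0 min to 60.0 min, while the second substrate left, reckoned from the mean target reading of each stretch, goes from 25.7 mM to 12.8 mM. So the order along the run, the percent the rate falls for one percent less second substrate left, reads 0.292, on a scale where zero means the rate does not notice and one means it follows in proportion.

What does that make the order in the charge? At 10% conversion 32.8 mM is left, so one percent more charge means 1.25 percent more left. If the reading holds there, my figure is 0.365.

The forecast, which says “the enzyme is nearly saturated in second substrate”, gives 0.17, between 0.03 and 0.4, lower than my figure.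

The simulation gives 0.35.

    ternary complex → enzyme + target (k = 37.3 /s)
    starting material + enzyme ⇌ starting complex (K = 69.2 /M, k = 3070 /M/s)
    second substrate + starting complex ⇌ ternary complex (K = 54.0 /M, k = 15800 /M/s)
    solid substrate ⇌ starting material, rate k4*(cs4 - [starting material]) while solid is left; crystals form when [starting material] > cs4 (solubility = 32.0 mM, k = 4.07 × 10⁻⁴ /s)

In the flask at 0.544 h, when that conversion is reached, enzyme is 53.1% of the catalyst and target is made at 0.0200 M/h. Target comes from the ternary complex, so I put the order along the run on it. In the flask, from 0.400 h to 2.00 h, second substrate falls from 86.9% to 18.8% of its charge; an order of 0.292 then reckons the ternary complex from 27.2% of the catalyst down to 17.4%, and it stands at 16.0%.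

All runs come from a simulation for substances that don't exist, noise included.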